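**Plan** (carbons carry labdane numbers C1–C20)
1. Cuts: ring B is opened at its two opposite bonds C5–C10 and C7–C8, which unravels both rings to the acyclic enone–enal–alkyne 19. Then 19 is cut at C5=C6 (Wittig), C1–C2 (carbonyl-ene) and C8–C9 (SN2′ alkynylation) into nerol-derived enyne 6 and malonate-derived aldehyde 14.
2. Enabling feature: C10 is the β-carbon of the C2 ketone and C5 the β-carbon of a C7 aldehyde, so a reductive β,β-coupling of enone and enal closes ring A. The C7 carbinol beside the C8=C17H2 methylidene is what a ketyl radical leaves on adding to a terminal alkyne, and that closes ring B.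
3. Forward: nerol → 6; dimethyl methylmalonate → 14; ene union, oxidation, isomerisation, Swern, Wittig → 19; one tin hydride radical-chain operation closes ring A and then ring B (21); ketal, ester reduction, acetylation, deprotection → 25.
4. Stereochemistry: 13Z from nerol; C9 from the copper-catalysed SN2′ alkynylation; C4 from esterase desymmetrisation; C5 and C10 from the ring-A chair (axial C19 ester, E-enone); C7 from the ring-B chair (axial stannyloxy group).

Key step: step 16

Remark: pig liver esterase is assumed to deliver the (S)-half-ester 9; from the antipode the same 11 would follow by reducing the ester group and esterifying the acid.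

Step 1
Reactants: 1 nerol, (2Z)-3,7-dimethylocta-2,6-dien-1-ol
Product: 2 tert-butyl{[(2Z)-3,7-dimethylocta-2,6-dien-1-yl]oxy}dimethylsilane
Conditions: TBSCl, imidazole, DMF, 0 °C → rt
Reagents that add atoms: tert-butyl(chloro)dimethylsilane, CC(C)(C)[Si](C)(C)Cl
Why: Silyl ether formation protects O15 for the whole route; no stereocentre is formed and the Z alkene of nerol, the later C13 alkene, is not touched.

Step 2
Reactants: 2 tert-butyl{[(2Z)-3,7-dimethylocta-2,6-dien-1-yl]oxy}dimethylsilane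
Product: 3 (2E,6Z)-8-{[tert-butyl(dimethyl)silyl]oxy}-2,6-dimethylocta-2,6-dien-1-ol
Conditions: SeO2 (cat.), t-BuOOH, salicylic acid (cat.), CH2Cl2, rt
Reagents that add atoms: tert-butyl hydroperoxide, CC(C)(C)OO; selenium dioxide, O=[Se]=O
Why: Selenium dioxide allylic oxidation (ene reaction, then 2,3-sigmatropic shift) should attack the electron-richer terminal alkene at its E-methyl group and give the E allylic alcohol, the other alkene being deactivated by its allylic silyloxy group.

Step 3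
Reactants: 3 (2E,6Z)-8-{[tert-butyl(dimethyl)silyl]oxy}-2,6-dimethylocta-2,6-dien-1-ol
Product: 4 (2E,6Z)-8-{[tert-butyl(dimethyl)silyl]oxy}-2,6-dimethylocta-2,6-dien-1-yl diethyl phosphate
Conditions: (EtO)2P(O)Cl, pyridine, DMAP (cat.), CH2Cl2, 0 °C
Reagents that add atoms: diethyl chlorophosphate, CCOP(=O)(Cl)OCC
Why: Phosphorylation of the primary allylic alcohol installs the leaving group for the allylic substitution; no stereocentre is involved.

Step 4
Reactants: 4 (2E,6Z)-8-{[tert-butyl(dimethyl)silyl]oxy}-2,6-dimethylocta-2,6-dien-1-yl diethyl phosphate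
Product: 5 tert-butyl(dimethyl){[(2Z,6R)-3-methyl-6-(prop-1-en-2-yl)-8-(trimethylsilyl)oct-2-en-7-yn-1-yl]oxy}silane
Conditions: Me3SiC≡CH, i-Bu2AlH, Et3N (cat.), hexanes, 0 °C → rt; then 4, CuCl2·2H2O (cat.), chiral sulfonate-bearing imidazolinium salt (cat., carbene precursor), THF, −30 °C
Reagents that add atoms: ethynyl(trimethyl)silane, C#C[Si](C)(C)C
Why: Copper-catalysed enantioselective allylic substitution with an alkynylaluminium reagent should run in the SN2′ sense, so that the alkynyl group enters at C9 and the 1,1-disubstituted alkene is formed; the chiral carbene ligand on copper selects the alkene face and thereby the R configuration at C9.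

Step 5
Reactants: 5 tert-butyl(dimethyl){[(2Z,6R)-3-methyl-6-(prop-1-en-2-yl)-8-(trimethylsilyl)oct-2-en-7-yn-1-yl]oxy}silane
Product: 6 tert-butyl(dimethyl){[(2Z,6R)-3-methyl-6-(prop-1-en-2-yl)oct-2-en-7-yn-1-yl]oxy}silane
Conditions: K2CO3 (cat.), MeOH, rt
Reagents that add atoms: none
Why: Base-mediated protodesilylation of an alkynylsilane frees the terminal alkyne; the silyl ether and the C9 centre are not affected.

Step 6
Reactants: 7 dimethyl 2-methylpropanedioate (dimethyl methylmalonate)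
Product: 8 dimethyl 2-methyl-2-(prop-2-en-1-yl)propanedioate
Conditions: NaH, allyl bromide, THF, 0 °C → rt
Reagents that add atoms: 3-bromoprop-1-ene, C=CCBr
Why: Malonate alkylation (SN2 of the sodium enolate on allyl bromide) builds the quaternary carbon C4 with two enantiotopic ester groups.

Step 7
Reactants: 8 dimethyl 2-methyl-2-(prop-2-en-1-yl)propanedioate
Product: 9 (2S)-2-(methoxycarbonyl)-2-methylpent-4-enoic acid
Conditions: pig liver esterase, phosphate buffer (pH 7), rt; then acidify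
Reagents that add atoms: water, O
Why: Enzymatic desymmetrisation (enantiotopic-group-selective ester hydrolysis) turns the prochiral diester into one half-ester and so sets the quaternary centre C4.

Step 8
Reactants: 9 (2S)-2-(methoxycarbonyl)-2-methylpent-4-enoic acid
Product: 11 methyl (2S)-2-(hydroxymethyl)-2-methylpent-4-enoate, via mixed anhydride 10 (not isolated)
Conditions: i-BuOCOCl, N-methylmorpholine, THF, −15 °C; then NaBH4, MeOH, 0 °C
Reagents that add atoms: none
Why: Mixed-anhydride activation followed by borohydride reduction reduces the carboxylic acid chemoselectively beside the methyl ester and the alkene; the quaternary centre is not touched.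

Step 9
Reactants: 11 methyl (2S)-2-(hydroxymethyl)-2-methylpent-4-enoate
Product: 12 methyl (2S)-2-methyl-2-{[(triethylsilyl)oxy]methyl}pent-4-enoate
Conditions: TESCl, imidazole, CH2Cl2, 0 °C
Reagents that add atoms: chlorotriethylsilane, CC[Si](Cl)(CC)CC
Why: Silylation of the primary neopentyl alcohol with a triethylsilyl group, which can later be oxidised off in the presence of the tert-butyldimethylsilyl ether.

Step 10
Reactants: 12 methyl (2S)-2-methyl-2-{[(triethylsilyl)oxy]methyl}pent-4-enoate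
Product: 14 methyl (2S)-2-methyl-4-oxo-2-{[(triethylsilyl)oxy]methyl}butanoate, via ozonide 13 (not isolated)
Conditions: O3, CH2Cl2, −78 °C; then PPh3, −78 °C → rt
Reagents that add atoms: ozone, [O-][O+]=O
Why: Ozonolysis with reductive work-up cleaves the terminal alkene to the C2 aldehyde; ester and silyl ether are inert.

Step 11
Reactants: 6 tert-butyl(dimethyl){[(2Z,6R)-3-methyl-6-(prop-1-en-2-yl)oct-2-en-7-yn-1-yl]oxy}silane; 14 methyl (2S)-2-methyl-4-oxo-2-{[(triethylsilyl)oxy]methyl}butanoate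
Product: 15 methyl (2S,4RS,7R,10Z)-12-{[tert-butyl(dimethyl)silyl]oxy}-7-ethynyl-4-hydroxy-2,10-dimethyl-6-methylidene-2-{[(triethylsilyl)oxy]methyl}dodec-10-enoate
Conditions: Me2AlCl, CH2Cl2, −78 → −30 °C; cold aqueous quench; used at once
Reagents that add atoms: none
Why: Lewis-acid-promoted carbonyl-ene reaction: the 1,1-disubstituted alkene of 6 attacks the activated aldehyde through its CH2 terminus (new C1–C2 bond) while a methyl hydrogen is transferred, which leaves the C10=C20 methylidene; the new carbinol centre forms as a mixture that step 12 removes.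

Step 12
Reactants: 15 methyl (2S,4RS,7R,10Z)-12-{[tert-butyl(dimethyl)silyl]oxy}-7-ethynyl-4-hydroxy-2,10-dimethyl-6-methylidene-2-{[(triethylsilyl)oxy]methyl}dodec-10-enoate
Product: 16 methyl (2S,7R,10Z)-12-{[tert-butyl(dimethyl)silyl]oxy}-7-ethynyl-2,10-dimethyl-6-methylidene-4-oxo-2-{[(triethylsilyl)oxy]methyl}dodec-10-enoate
Conditions: Dess–Martin periodinane, CH2Cl2, 0 °C → rt
Reagents that add atoms: none
Why: Dess–Martin oxidation under neutral conditions gives the β,γ-unsaturated ketone without touching the silyl ethers or the alkyne, and it prevents lactonisation of the γ-hydroxy ester.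

Step 13
Reactants: 16 methyl (2S,7R,10Z)-12-{[tert-butyl(dimethyl)silyl]oxy}-7-ethynyl-2,10-dimethyl-6-methylidene-4-oxo-2-{[(triethylsilyl)oxy]methyl}dodec-10-enoate
Product: 17 methyl (2S,5E,7S,10Z)-12-{[tert-butyl(dimethyl)silyl]oxy}-7-ethynyl-2,6,10-trimethyl-4-oxo-2-{[(triethylsilyl)oxy]methyl}dodeca-5,10-dienoate
Conditions: DBU (cat.), CH2Cl2, 0 °C
Reagents that add atoms: none
Why: Base-catalysed isomerisation through the dienolate (1,3-prototropic shift) moves the alkene into conjugation; the E isomer with the C9 branch trans to the acyl group is the thermodynamic one, and the less acidic C9–H should survive catalytic DBU at 0 °C (the descriptor at C9 changes by priority only).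

Step 14
Reactants: 17 methyl (2S,5E,7S,10Z)-12-{[tert-butyl(dimethyl)silyl]oxy}-7-ethynyl-2,6,10-trimethyl-4-oxo-2-{[(triethylsilyl)oxy]methyl}dodeca-5,10-dienoate
Product: 18 methyl (2S,5E,7S,10Z)-12-{[tert-butyl(dimethyl)silyl]oxy}-7-ethynyl-2-formyl-2,6,10-trimethyl-4-oxododeca-5,10-dienoate
Conditions: (COCl)2, DMSO, CH2Cl2, −78 → −30 °C; then Et3N
Reagents that add atoms: none
Why: Swern oxidation: activated DMSO converts a primary triethylsilyl ether directly into the aldehyde while the tert-butyldimethylsilyl ether is left, so deprotection and oxidation are one operation.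

Step 15
Reactants: 18 methyl (2S,5E,7S,10Z)-12-{[tert-butyl(dimethyl)silyl]oxy}-7-ethynyl-2-formyl-2,6,10-trimethyl-4-oxododeca-5,10-dienoate
Product: 19 methyl (2S,5E,7S,10Z)-12-{[tert-butyl(dimethyl)silyl]oxy}-7-ethynyl-2,6,10-trimethyl-4-oxo-2-[(1E)-3-oxoprop-1-en-1-yl]dodeca-5,10-dienoate
Conditions: Ph3P=CHCHO, toluene, 80 °C
Reagents that add atoms: (triphenylphosphoranylidene)acetaldehyde, O=CC=P(c1ccccc1)(c1ccccc1)c1ccccc1
Why: Wittig olefination with the stabilised formylmethylene ylide reacts only at the aldehyde and gives the E-enal, the C5=C6–C7 acrolein unit.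

Step 16
Reactants: 19 methyl (2S,5E,7S,10Z)-12-{[tert-butyl(dimethyl)silyl]oxy}-7-ethynyl-2,6,10-trimethyl-4-oxo-2-[(1E)-3-oxoprop-1-en-1-yl]dodeca-5,10-dienoate
Product: 21 methyl (4S,5R,7R,9R,10R,13Z)-15-{[tert-butyl(dimethyl)silyl]oxy}-7-hydroxy-2-oxolabda-8(17),13-dien-19-oate (7α-OH, 5α-H, 9α-H, 10β-CH3, 4α-CH3), via keto aldehyde 20 (not isolated)
Conditions: Bu3SnH (2.5 equiv, syringe pump), AIBN (cat.), MeOH (5 equiv), PhH (5 mM), 80 °C; then 1 M HCl, Et2O
Reagents that add atoms: none
Why: Bu3Sn radical adds reversibly to the oxygen of either conjugated carbonyl to give an O-stannyl allyl radical, and coupling of C10 (β-carbon of the enone) with C5 (β-carbon of the enal) closes ring A by 6-exo-trig attack on the enal; the α-carbonyl radical takes hydrogen from Bu3SnH, methanol protonates the tin enolate to keto aldehyde 20, and a second chain (Bu3Sn radical on the aldehyde oxygen, 6-exo-dig attack of the C7 ketyl radical on alkyne carbon C8, hydrogen transfer to the C17 vinyl radical) closes ring B as the 8(17)-methylidene 7-carbinol. The closest known reaction types are the tin hydride cyclisation of enones through allylic O-stannyl ketyl radicals onto acrylate-type acceptors and the stannane-mediated ketyl–alkyne (aldehyde–alkyne) radical cyclisation. Ring A closes through a chair in which the E geometry of the enone places methyl C20 axial and the C9 branch equatorial and the enal arm is equatorial, which gives the trans relation of H5 and C20. Of the two such chairs the one with the planar ester C19 axial (1,3-diaxial to C20) should be preferred over the one with two axial methyl groups, so the C4 centre fixes the absolute sense at C5 and C10; in the ring-B chair the stannyloxy group on C7 should sit axial, away from the developing exocyclic C8=C17 bond (allylic 1,3-strain), with only H5 and H9 as syn-axial partners, which is the 7α-alcohol. The step needs ring closure to outrun hydrogen transfer (slow addition of Bu3SnH at high dilution) and ring A to form before ring B, which the substrate secures because C7 and C8 come within reach only once the C5–C10 bond exists, while addition of the tin radical to the alkyne is reversible and the trisubstituted C13 alkene and the ester are not acceptors.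

Step 17
Reactants: 21 methyl (4S,5R,7R,9R,10R,13Z)-15-{[tert-butyl(dimethyl)silyl]oxy}-7-hydroxy-2-oxolabda-8(17),13-dien-19-oate
Product: 22 methyl (4S,5R,7R,9R,10R,13Z)-15-{[tert-butyl(dimethyl)silyl]oxy}-2,2-(ethane-1,2-diyldioxy)-7-hydroxylabda-8(17),13-dien-19-oate
Conditions: Me3SiOCH2CH2OSiMe3, TMSOTf (cat.), CH2Cl2, −78 °C; aq. NaHCO3
Reagents that add atoms: 1,2-bis(trimethylsilyloxy)ethane, C[Si](C)(C)OCCO[Si](C)(C)C
Why: Acid-catalysed ketalisation with the bis-silyl ether of ethylene glycol masks the C2 ketone at low temperature so that the ester can be reduced; no stereocentre is affected.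

Step 18
Reactants: 22 methyl (4S,5R,7R,9R,10R,13Z)-15-{[tert-butyl(dimethyl)silyl]oxy}-2,2-(ethane-1,2-diyldioxy)-7-hydroxylabda-8(17),13-dien-19-oate
Product: 23 (4S,5R,7R,9R,10S,13Z)-15-{[tert-butyl(dimethyl)silyl]oxy}-2,2-(ethane-1,2-diyldioxy)labda-8(17),13-diene-7,19-diol
Conditions: LiAlH4, THF, 0 °C → reflux
Reagents that add atoms: none
Why: Hydride reduction of the hindered axial methyl ester gives the C19 primary alcohol; ketal, silyl ether and alkenes are inert (the C10 descriptor changes by priority only).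

Step 19
Reactants: 23 (4S,5R,7R,9R,10S,13Z)-15-{[tert-butyl(dimethyl)silyl]oxy}-2,2-(ethane-1,2-diyldioxy)labda-8(17),13-diene-7,19-diol
Product: 24 (4S,5R,7R,9R,10S,13Z)-15-{[tert-butyl(dimethyl)silyl]oxy}-2,2-(ethane-1,2-diyldioxy)-7-hydroxylabda-8(17),13-dien-19-yl acetate
Conditions: Ac2O (1.1 equiv), pyridine, CH2Cl2, 0 °C
Reagents that add atoms: acetic anhydride, CC(=O)OC(C)=O
Why: Selective acylation: the primary C19 alcohol should be acetylated much faster than the axial, allylic secondary C7 alcohol.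

Step 20
Reactants: 24 (4S,5R,7R,9R,10S,13Z)-15-{[tert-butyl(dimethyl)silyl]oxy}-2,2-(ethane-1,2-diyldioxy)-7-hydroxylabda-8(17),13-dien-19-yl acetate
Product: 25 (4S,5R,7R,9R,10S,13Z)-7,15-dihydroxy-2-oxolabda-8(17),13-dien-19-yl acetate (target)
Conditions: 1 M aq. HCl, THF, rt
Reagents that add atoms: water, O
Why: Acid hydrolysis removes the dioxolane and the primary silyl ether in one operation and leaves the acetate and the allylic alcohol.

**Compound list**
1 | nerol, (2Z)-3,7-dimethylocta-2,6-dien-1-ol | CC(C)=CCC/C(C)=C\CO | starting material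
2 | tert-butyl{[(2Z)-3,7-dimethylocta-2,6-dien-1-yl]oxy}dimethylsilane | CC(C)=CCC/C(C)=C\CO[Si](C)(C)C(C)(C)C | intermediate
3 | (2E,6Z)-8-{[tert-butyl(dimethyl)silyl]oxy}-2,6-dimethylocta-2,6-dien-1-ol | OC/C(C)=C/CC/C(C)=C\CO[Si](C)(C)C(C)(C)C | intermediate
4 | (2E,6Z)-8-{[tert-butyl(dimethyl)silyl]oxy}-2,6-dimethylocta-2,6-dien-1-yl diethyl phosphate | CCOP(=O)(OCC)OC/C(C)=C/CC/C(C)=C\CO[Si](C)(C)C(C)(C)C | intermediate
5 | tert-butyl(dimethyl){[(2Z,6R)-3-methyl-6-(prop-1-en-2-yl)-8-(trimethylsilyl)oct-2-en-7-yn-1-yl]oxy}silane | C=C(C)[C@H](C#C[Si](C)(C)C)CC/C(C)=C\CO[Si](C)(C)C(C)(C)C | intermediate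
6 | tert-butyl(dimethyl){[(2Z,6R)-3-methyl-6-(prop-1-en-2-yl)oct-2-en-7-yn-1-yl]oxy}silane | C=C(C)[C@H](C#C)CC/C(C)=C\CO[Si](C)(C)C(C)(C)C | intermediate
7 | dimethyl 2-methylpropanedioate (dimethyl methylmalonate) | COC(=O)C(C)C(=O)OC | starting material
8 | dimethyl 2-methyl-2-(prop-2-en-1-yl)propanedioate | C=CCC(C)(C(=O)OC)C(=O)OC | intermediate
9 | (2S)-2-(methoxycarbonyl)-2-methylpent-4-enoic acid | C=CC[C@](C)(C(=O)OC)C(=O)O | intermediate
10 | mixed isobutyl carbonic anhydride of acid 9 (quaternary centre unchanged) | C=CC[C@](C)(C(=O)OC)C(=O)OC(=O)OCC(C)C | intermediate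
11 | methyl (2S)-2-(hydroxymethyl)-2-methylpent-4-enoate | C=CC[C@](C)(C(=O)OC)CO | intermediate
12 | methyl (2S)-2-methyl-2-{[(triethylsilyl)oxy]methyl}pent-4-enoate | C=CC[C@](C)(C(=O)OC)CO[Si](CC)(CC)CC | intermediate
13 | methyl (2S)-2-methyl-2-{[(triethylsilyl)oxy]methyl}-3-(1,2,4-trioxolan-3-yl)propanoate (ozonide, trioxolane carbon unspecified) | C1OOC(C[C@](C)(C(=O)OC)CO[Si](CC)(CC)CC)O1 | intermediate
14 | methyl (2S)-2-methyl-4-oxo-2-{[(triethylsilyl)oxy]methyl}butanoate | O=CC[C@](C)(C(=O)OC)CO[Si](CC)(CC)CC | intermediate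
15 | methyl (2S,4RS,7R,10Z)-12-{[tert-butyl(dimethyl)silyl]oxy}-7-ethynyl-4-hydroxy-2,10-dimethyl-6-methylidene-2-{[(triethylsilyl)oxy]methyl}dodec-10-enoate | C=C(CC(O)C[C@](C)(C(=O)OC)CO[Si](CC)(CC)CC)[C@H](C#C)CC/C(C)=C\CO[Si](C)(C)C(C)(C)C | intermediate
16 | methyl (2S,7R,10Z)-12-{[tert-butyl(dimethyl)silyl]oxy}-7-ethynyl-2,10-dimethyl-6-methylidene-4-oxo-2-{[(triethylsilyl)oxy]methyl}dodec-10-enoate | C=C(CC(=O)C[C@](C)(C(=O)OC)CO[Si](CC)(CC)CC)[C@H](C#C)CC/C(C)=C\CO[Si](C)(C)C(C)(C)C | intermediate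
17 | methyl (2S,5E,7S,10Z)-12-{[tert-butyl(dimethyl)silyl]oxy}-7-ethynyl-2,6,10-trimethyl-4-oxo-2-{[(triethylsilyl)oxy]methyl}dodeca-5,10-dienoate | C/C(=C\C(=O)C[C@](C)(C(=O)OC)CO[Si](CC)(CC)CC)[C@H](C#C)CC/C(C)=C\CO[Si](C)(C)C(C)(C)C | intermediate
18 | methyl (2S,5E,7S,10Z)-12-{[tert-butyl(dimethyl)silyl]oxy}-7-ethynyl-2-formyl-2,6,10-trimethyl-4-oxododeca-5,10-dienoate | C/C(=C\C(=O)C[C@](C)(C(=O)OC)C=O)[C@H](C#C)CC/C(C)=C\CO[Si](C)(C)C(C)(C)C | intermediate
19 | methyl (2S,5E,7S,10Z)-12-{[tert-butyl(dimethyl)silyl]oxy}-7-ethynyl-2,6,10-trimethyl-4-oxo-2-[(1E)-3-oxoprop-1-en-1-yl]dodeca-5,10-dienoate | C/C(=C\C(=O)C[C@](C)(C(=O)OC)/C=C/C=O)[C@H](C#C)CC/C(C)=C\CO[Si](C)(C)C(C)(C)C | intermediate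
20 | methyl (4S,5R,9S,10R,13Z)-15-{[tert-butyl(dimethyl)silyl]oxy}-2,7-dioxo-7,8-secolabd-13-en-8(17)-yn-19-oate (ring A closed, C7 aldehyde and C8 alkyne open; 5α-H, 9α-H, 10β-CH3) | O=CC[C@H]1[C@@](C)(C(=O)OC)CC(=O)C[C@]1(C)[C@H](C#C)CC/C(C)=C\CO[Si](C)(C)C(C)(C)C | intermediate
21 | methyl (4S,5R,7R,9R,10R,13Z)-15-{[tert-butyl(dimethyl)silyl]oxy}-7-hydroxy-2-oxolabda-8(17),13-dien-19-oate | C=C1[C@H](O)C[C@H]2[C@@](C)(C(=O)OC)CC(=O)C[C@]2(C)[C@H]1CC/C(C)=C\CO[Si](C)(C)C(C)(C)C | intermediate
22 | methyl (4S,5R,7R,9R,10R,13Z)-15-{[tert-butyl(dimethyl)silyl]oxy}-2,2-(ethane-1,2-diyldioxy)-7-hydroxylabda-8(17),13-dien-19-oate | C=C1[C@H](O)C[C@H]2[C@@](C)(C(=O)OC)CC3(OCCO3)C[C@]2(C)[C@H]1CC/C(C)=C\CO[Si](C)(C)C(C)(C)C | intermediate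
23 | (4S,5R,7R,9R,10S,13Z)-15-{[tert-butyl(dimethyl)silyl]oxy}-2,2-(ethane-1,2-diyldioxy)labda-8(17),13-diene-7,19-diol | C=C1[C@H](O)C[C@H]2[C@@](C)(CO)CC3(OCCO3)C[C@]2(C)[C@H]1CC/C(C)=C\CO[Si](C)(C)C(C)(C)C | intermediate
24 | (4S,5R,7R,9R,10S,13Z)-15-{[tert-butyl(dimethyl)silyl]oxy}-2,2-(ethane-1,2-diyldioxy)-7-hydroxylabda-8(17),13-dien-19-yl acetate | C=C1[C@H](O)C[C@H]2[C@@](C)(COC(C)=O)CC3(OCCO3)C[C@]2(C)[C@H]1CC/C(C)=C\CO[Si](C)(C)C(C)(C)C | intermediate
25 | (4S,5R,7R,9R,10S,13Z)-7,15-dihydroxy-2-oxolabda-8(17),13-dien-19-yl acetate (7α-OH, 19-OAc on the 4β-CH2) | C=C1[C@H](O)C[C@H]2[C@@](C)(COC(C)=O)CC(=O)C[C@]2(C)[C@H]1CC/C(C)=C\CO | target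

**Totals and risks**
Total step count: 20. Longest linear sequence: 15 steps (steps 1–5 then 11–20, or steps 6–10 then 11–20).

Steps most likely to fail: 16, 11 and 4.

Step 16. Hydrogen transfer may reach the C10 or C7 radical before ring closure, the alkyne may be hydrostannylated for good, the C17 vinyl radical may shift by 1,5-hydrogen transfer, or the facial selectivity in the ring-A chair may be poor.

Step 11. The hydrogen may be transferred from C9 instead of the methyl group, the ene reaction may compete at the trisubstituted alkene, or the γ-hydroxy ester may lactonise. The fallback sets out from 14 (and uses 5) and comes back at 17, replacing the ene union by olefin cross-metathesis. Vinylmagnesium bromide (THF, −78 °C) would add to 14 to give methyl (2S,4RS)-4-hydroxy-2-methyl-2-{[(triethylsilyl)oxy]methyl}hex-5-enoate F1, and Dess–Martin oxidation would give methyl (2S)-2-methyl-4-oxo-2-{[(triethylsilyl)oxy]methyl}hex-5-enoate F2. Cross-metathesis of F2 with the isopropenyl group of 5 (second-generation Grubbs catalyst, CH2Cl2, 40 °C) would give the E-enone methyl (2S,5E,7R,10Z)-12-{[tert-butyl(dimethyl)silyl]oxy}-2,6,10-trimethyl-4-oxo-2-{[(triethylsilyl)oxy]methyl}-7-[(trimethylsilyl)ethynyl]dodeca-5,10-dienoate F3 directly. K2CO3 in MeOH at 0 °C removes the alkynyl silyl group and gives 17.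

Step 4. The SN2′ versus SN2 selectivity or the enantioselectivity may be poor on this β-methyl allylic phosphate. The fallback sets out from 3 and comes back at 5, setting C9 by substrate-directed epoxide chemistry. Sharpless asymmetric epoxidation of 3 (Ti(OiPr)4, L-(+)-diethyl tartrate, t-BuOOH, 4 Å sieves, −20 °C) would give [(2S,3S)-3-[(3Z)-5-{[tert-butyl(dimethyl)silyl]oxy}-3-methylpent-3-en-1-yl]-2-methyloxiran-2-yl]methanol F4. Diethyl[(trimethylsilyl)ethynyl]aluminium (from the lithium acetylide and Et2AlCl, toluene, 0 °C) opens the epoxide at the carbon remote from the hydroxyl (C9) with inversion to give (2R,3S,6Z)-8-{[tert-butyl(dimethyl)silyl]oxy}-2,6-dimethyl-3-[(trimethylsilyl)ethynyl]oct-6-ene-1,2-diol F5. 1,1′-Thiocarbonyldiimidazole gives (4R)-4-[(1S,4Z)-6-{[tert-butyl(dimethyl)silyl]oxy}-4-methyl-1-[(trimethylsilyl)ethynyl]hex-4-en-1-yl]-4-methyl-1,3-dioxolane-2-thione F6, and Corey–Winter olefination (P(OMe)3, 110 °C) gives the 1,1-disubstituted alkene of 5.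

**Further compounds**
F1 | step 11 | methyl (2S,4RS)-4-hydroxy-2-methyl-2-{[(triethylsilyl)oxy]methyl}hex-5-enoate | C=CC(O)C[C@](C)(C(=O)OC)CO[Si](CC)(CC)CC
F2 | step 11 | methyl (2S)-2-methyl-4-oxo-2-{[(triethylsilyl)oxy]methyl}hex-5-enoate | C=CC(=O)C[C@](C)(C(=O)OC)CO[Si](CC)(CC)CC
F3 | step 11 | methyl (2S,5E,7R,10Z)-12-{[tert-butyl(dimethyl)silyl]oxy}-2,6,10-trimethyl-4-oxo-2-{[(triethylsilyl)oxy]methyl}-7-[(trimethylsilyl)ethynyl]dodeca-5,10-dienoate | C/C(=C\C(=O)C[C@](C)(C(=O)OC)CO[Si](CC)(CC)CC)[C@H](C#C[Si](C)(C)C)CC/C(C)=C\CO[Si](C)(C)C(C)(C)C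
F4 | step 4 | [(2S,3S)-3-[(3Z)-5-{[tert-butyl(dimethyl)silyl]oxy}-3-methylpent-3-en-1-yl]-2-methyloxiran-2-yl]methanol | OC[C@]1(C)O[C@H]1CC/C(C)=C\CO[Si](C)(C)C(C)(C)C
F5 | step 4 | (2R,3S,6Z)-8-{[tert-butyl(dimethyl)silyl]oxy}-2,6-dimethyl-3-[(trimethylsilyl)ethynyl]oct-6-ene-1,2-diol | OC[C@](C)(O)[C@H](C#C[Si](C)(C)C)CC/C(C)=C\CO[Si](C)(C)C(C)(C)C
F6 | step 4 | (4R)-4-[(1S,4Z)-6-{[tert-butyl(dimethyl)silyl]oxy}-4-methyl-1-[(trimethylsilyl)ethynyl]hex-4-en-1-yl]-4-methyl-1,3-dioxolane-2-thione | S=C1OC[C@@](C)([C@H](C#C[Si](C)(C)C)CC/C(C)=C\CO[Si](C)(C)C(C)(C)C)O1
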